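## The problem

Compound 14 is an open-chain tridepside with no stereocentre: three benzene rings are held together by two aryl ester bonds and nothing else, so the task is one of connectivity, regiochemistry and functional-group tolerance. The carbonyl on C1 of ring A (a 2,4,5-trimethoxy-6-methylbenzoyl unit) is bound to the C4 oxygen of ring B (an orsellinoyl unit), and the ring B carbonyl is bound to the C4 oxygen of ring C (orsellinic acid with its carboxyl free). Both acyl carbons carry two ortho substituents (methoxy and methyl on ring A, hydroxyl and methyl on ring B), which makes each esterification hindered. Rings B and C each offer two phenols, of which only the C4 hydroxyl may be acylated. The ester links are cleaved or transesterified by hydroxide, alkoxides and nucleophilic amines, the terminal salicylic acid decarboxylates on heating, and ring A is an electron-rich hydroquinone dimethyl ether that strong oxidants convert to a quinone; the carboxyl must therefore be unveiled last under neutral conditions. The enabling feature is that the ring A carbonyl carbon sits on C1, between the C2 methoxy and the C6 methyl and para to the C4 methoxy. This is the position at which the parent arene 4 is expected to be halogenated most readily, so C1 can be supplied as an aryl iodide and the hindered carbonyl carbon as carbon monoxide.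

## Retrosynthesis

**14 from 13.** The last bond cut is the benzyl–oxygen bond of a benzyl ester. Hydrogenolysis is neutral and leaves aryl esters and aryl methyl ethers alone, whereas saponification of an alkyl ester would cleave both depside links. Benzyl ester 13 differs from the target only by this one group.

**13 from 11 and 8.** The ring B acyl–oxygen bond is cut, giving acid 11 and benzyl orsellinate 8. Making this bond after the ring A–ring B bond lets the single phenol 8 serve twice and keeps the benzyl ester as the only protecting group. The reverse order would need a ring B acid with its C4 hydroxyl masked by a group orthogonal to the terminal benzyl ester. The forward reaction must acylate the C4 hydroxyl of 8 with a salicylic-type acid that keeps its own chelated C2 hydroxyl free.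

**11 from 10.** The benzyl ester of 10 is cut by hydrogenolysis, the same neutral operation as at the end. The precursor 10 is the direct product of the key step, and nothing more is asked of the forward reaction than tolerance of one aryl ester.

**10 from 5, 9 and 8.** Two bonds are cut together: ring A C1–C(=O) and C(=O)–O(ring B C4). The fragments are aryl iodide 5, carbon monoxide 9 and phenol 8. The neighbouring one-bond cut at the acyl–oxygen bond alone would need a di-ortho-substituted aroyl electrophile to be prepared, purified and activated toward a phenol. In the three-component cut the acyl group is created on palladium and passed directly to the phenoxide. The precursors are much simpler: a pentasubstituted iodoarene, a gas and a one-step derivative of a purchasable acid. The forward reaction must insert CO faster than it couples aryl and oxygen directly, and must choose the C4 over the C2 hydroxyl of 8.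

**5 from 4.** The C1–I bond is cut to give 1,2,5-trimethoxy-3-methylbenzene 4. Of its two free positions, the one between methyl and methoxy is para to a methoxy group and the other lies between two methoxy groups, so electrophilic iodination should go to the former. The forward reaction is asked only for this regiocontrol and for mono-iodination.

**4 from 2 by way of 3.** Arene 4 is cut at two O–CH3 bonds to hydroquinone 3, which is the reduced form of quinone 2. Reduction and methylation in one flask avoid handling the air-sensitive hydroquinone 3.

**2 from 1.** Quinone 2 is cut at its C–O bond para to the hydroxyl of the purchasable 3-methoxy-5-methylphenol 1. Oxidation at the only free para position places the third oxygen without any regiochemical ambiguity.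

**8 from 6 and 7.** The benzyl–oxygen bond is cut to orsellinic acid 6 and benzyl bromide 7. The forward reaction is alkylation of a carboxylate in the presence of two free phenols.

## Roads not taken

**Alternative 1:** Ring A is cut into ethyl acetoacetate A3 and methyl (Z)-2-methoxybut-2-enoate A2. In the forward key step the sodium enolate of A3 adds to A2, and the acetyl methyl group of the adduct then closes onto the methyl ester by intramolecular Claisen condensation. The product is the cyclohexane-1,3-dione ethyl 5-methoxy-6-methyl-2,4-dioxocyclohexane-1-carboxylate A1. Dehydrogenation of A1 would give ethyl 2,4-dihydroxy-5-methoxy-6-methylbenzoate A4. Double O-methylation of A4 followed by saponification would give 2,4,5-trimethoxy-6-methylbenzoic acid A5, to be esterified with 8.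
- Merits: the materials are cheap and acyclic, and the ring A substitution pattern is fixed by construction. In this respect it is better than the chosen plan, which depends on the orientation of an electrophilic iodination. No palladium or CO is needed.
- Weak points: the Michael acceptor A2 is deactivated by its α-methoxy group and hindered by its β-methyl group. A1 can aromatise without any oxidant by losing methanol, which would erase the C5 oxygen that A4 is meant to carry. The sequence ends with hydrolysis of a di-ortho-substituted ester and activation of the hindered acid A5.
- Comparison: five operations are needed to reach 10 against four on the ring A line of the chosen plan. The chosen plan offsets its iodination risk by never making or activating the ring A acid.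

**Alternative 2:** Ring C is cut into benzyl (E)-5-diazo-3-methyl-4-oxopent-2-enoate A7 and (triisopropylsilyloxy)ethyne A8. Irradiation of A7 triggers a Wolff rearrangement to a vinylketene. This adds A8 in a [2+2] sense, and the resulting cyclobutenone opens and recloses by 6π electrocyclisation to benzyl 2-hydroxy-6-methyl-4-(triisopropylsilyloxy)benzoate A6.
- Merits: the annulation is regiospecific and delivers ring C with its two oxygens differentiated. The C2 hydroxyl of A6 could be capped before the C4 oxygen is unveiled. The chosen plan cannot do this as cheaply and has to rely on the intrinsic difference between a chelated and a free phenol.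
- Weak points: the strategic step is spent on the least demanding ring. Desilylation of A6 gives 8, which the chosen plan makes in one step from a purchasable acid. A diazo ketone, photochemistry and a sensitive siloxyalkyne are added, and the hindered ring A acyl transfer remains unsolved.
- Comparison: this is the longer road for this target, and it would be of interest mainly for ring C analogues.

**Alternative 3:** The C5–O bond of ring A is cut. Methyl 2-hydroxy-4-methoxy-6-methylbenzoate A9 is oxidised at a carbon anode in methanol, with LiClO4 as electrolyte, to the para-quinone monoketal methyl 3,3,4-trimethoxy-2-methyl-6-oxocyclohexa-1,4-diene-1-carboxylate A10. Reduction of A10 with loss of methanol would give methyl 2-hydroxy-4,5-dimethoxy-6-methylbenzoate A11. Methylation of the chelated phenol of A11 followed by saponification would give A5, to be esterified with 8.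
- Merits: the carboxyl carbon is present from the start, and the new oxygen enters para to the phenol with no ambiguity. This is more secure than the iodination of the chosen plan. No CO or palladium is needed and the oxidation uses no chemical oxidant.
- Weak points: an electrolysis set-up is required. The di-ortho-substituted methyl ester derived from A11 must be hydrolysed under forcing conditions. The hindered acid A5 must then be activated toward a phenol, which is the step the chosen plan avoids.
- Comparison: five operations from A9 to 10 stand against four from 1 to 10. The chosen plan accepts a regiochemical question in one iodination in exchange for a shorter sequence that creates the hindered ester directly.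

Key step: step 5

Assumption: 3-methoxy-5-methylphenol 1 and orsellinic acid 6 are taken as purchasable, and iodination of 4 is taken to follow the orientation usual for polymethoxyarenes (attack para to a methoxy group in preference to the site between two methoxy groups).

## Route

**Step 1**
Reactants: 1 3-methoxy-5-methylphenol
Product: 2 2-methoxy-6-methyl-1,4-benzoquinone
Conditions: (KSO3)2NO (2.2 equiv.), KH2PO4 buffer, H2O/acetone, 0 °C to rt
Reagents that add atoms: potassium nitrosodisulfonate, [K+].[K+].[O]N(S(=O)(=O)[O-])S(=O)(=O)[O-]
Why: Teuber oxidation: the nitrosodisulfonate radical removes the phenolic hydrogen, a second equivalent couples through oxygen at the free para position and loss of imidodisulfonate leaves the para-quinone; phenols with a free para position flanked by two substituents are standard substrates.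

**Step 2**
Reactants: 2 2-methoxy-6-methyl-1,4-benzoquinone
Product: 4 1,2,5-trimethoxy-3-methylbenzene, via 2-methoxy-6-methylbenzene-1,4-diol 3 (not isolated)
Conditions: Na2S2O4, Bu4NBr (cat.), THF/H2O, rt; then NaOH aq., Me2SO4, rt, under N2
Reagents that add atoms: dimethyl sulfate, COS(=O)(=O)OC
Why: One-pot reductive methylation of a quinone: dithionite reduces 2 to hydroquinone 3, which is O-methylated twice under phase-transfer Williamson conditions before air can re-oxidise it.

**Step 3**
Reactants: 4 1,2,5-trimethoxy-3-methylbenzene
Product: 5 2-iodo-1,4,5-trimethoxy-3-methylbenzene
Conditions: NIS (1.05 equiv.), TFA (cat.), MeCN, rt, dark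
Reagents that add atoms: N-iodosuccinimide, O=C1CCC(=O)N1I
Why: Electrophilic aromatic iodination with acid-activated NIS; the site between methyl and methoxy is para to one methoxy group and ortho to a second, whereas the other free site is activated only through ortho-methoxy and para-methyl donation and is shielded on both sides by methoxy groups, so the iodine should enter at the future ring A C1.

**Step 4**
Reactants: 6 orsellinic acid (2,4-dihydroxy-6-methylbenzoic acid); 7 benzyl bromide
Product: 8 benzyl orsellinate (benzyl 2,4-dihydroxy-6-methylbenzoate)
Conditions: KHCO3 (1.1 equiv.), DMF, rt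
Reagents that add atoms: none
Why: SN2 alkylation of the carboxylate; hydrogencarbonate deprotonates only the carboxylic acid, so both phenols stay free, and room temperature avoids decarboxylation of the acid.

**Step 5**
Reactants: 5 2-iodo-1,4,5-trimethoxy-3-methylbenzene; 9 carbon monoxide; 8 benzyl orsellinate
Product: 10 benzyl 2-hydroxy-6-methyl-4-[(2,4,5-trimethoxy-6-methylbenzoyl)oxy]benzoate
Conditions: Pd(OAc)2 (5 mol %), Xantphos (10 mol %), Et3N (2 equiv.), CO (1 atm), toluene, 90 °C
Reagents that add atoms: none
Why: Pd(OAc)2 is reduced in the flask to zerovalent palladium, which adds oxidatively into the ring A C1–I bond of 5; CO then inserts to give an aroylpalladium iodide, and the C4 phenoxide of 8, formed by Et3N, replaces iodide and is joined to the acyl carbon by reductive elimination, which returns zerovalent palladium. The closest known reaction type is the palladium-catalysed aryloxycarbonylation (carbonylative esterification) of aryl iodides with phenols. Two skeletal bonds form, ring A C1–C(=O) and C(=O)–O; no ring closes and no stereocentre arises. The step needs chemoselectivity between the two phenols of 8: the C2 hydroxyl is hydrogen-bonded to the adjacent ester carbonyl and crowded by it, whereas the C4 hydroxyl is para to the ester, more acidic and unhindered, so its phenoxide is the one formed and the one that reaches the metal. CO insertion must also outrun direct aryl–oxygen coupling; the two ortho substituents of the arylpalladium species favour insertion because it moves the metal one atom away from the crowded ring carbon. The wide bite angle of Xantphos (4,5-bis(diphenylphosphino)-9,9-dimethylxanthene) promotes acyl–oxygen reductive elimination from the hindered aroyl complex. The benzyl ester, the chelated phenol and the aryl methyl ethers are inert under these conditions.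

**Step 6**
Reactants: 10 benzyl 2-hydroxy-6-methyl-4-[(2,4,5-trimethoxy-6-methylbenzoyl)oxy]benzoate
Product: 11 2-hydroxy-6-methyl-4-[(2,4,5-trimethoxy-6-methylbenzoyl)oxy]benzoic acid
Conditions: H2 (1 atm), 10 % Pd/C, EtOAc, rt
Reagents that add atoms: none
Why: Hydrogenolysis of a benzyl ester; the aryl ester and the aryl methyl ethers are untouched, and the neutral conditions at room temperature avoid decarboxylation of the salicylic acid.

**Step 7**
Reactants: 11 2-hydroxy-6-methyl-4-[(2,4,5-trimethoxy-6-methylbenzoyl)oxy]benzoic acid; 8 benzyl orsellinate
Product: 13 benzyl 2-hydroxy-4-({2-hydroxy-6-methyl-4-[(2,4,5-trimethoxy-6-methylbenzoyl)oxy]benzoyl}oxy)-6-methylbenzoate, via mixed aroyl trifluoroacetyl anhydride 12 (not isolated)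
Conditions: (CF3CO)2O, toluene, rt
Reagents that add atoms: trifluoroacetic anhydride, O=C(OC(=O)C(F)(F)F)C(F)(F)F (its trifluoroacetyl group is carried only by intermediate 12, not by 13)
Why: Mixed-anhydride esterification as used classically for depsides: anhydride 12 transfers its aroyl group, whose acylium character is supported by the ortho hydroxyl, to the unhindered C4 phenol of 8, while the chelated C2 hydroxyls of both partners are poor nucleophiles and the existing aryl ester is stable in the acidic, non-nucleophilic medium.

**Step 8**
Reactants: 13 benzyl 2-hydroxy-4-({2-hydroxy-6-methyl-4-[(2,4,5-trimethoxy-6-methylbenzoyl)oxy]benzoyl}oxy)-6-methylbenzoate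
Product: 14 2-hydroxy-4-({2-hydroxy-6-methyl-4-[(2,4,5-trimethoxy-6-methylbenzoyl)oxy]benzoyl}oxy)-6-methylbenzoic acid
Conditions: H2 (1 atm), 10 % Pd/C, EtOAc, rt
Reagents that add atoms: none
Why: Hydrogenolysis of the terminal benzyl ester; both depside links are inert to H2 over Pd/C and the neutral conditions protect the decarboxylation-prone acid terminus.

## Compound list

1 | 3-methoxy-5-methylphenol | COc1cc(C)cc(O)c1 | starting material
2 | 2-methoxy-6-methyl-1,4-benzoquinone | COC1=CC(=O)C=C(C)C1=O | intermediate
3 | 2-methoxy-6-methylbenzene-1,4-diol | COc1cc(O)cc(C)c1O | intermediate (not isolated)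
4 | 1,2,5-trimethoxy-3-methylbenzene | COc1cc(OC)cc(C)c1OC | intermediate
5 | 2-iodo-1,4,5-trimethoxy-3-methylbenzene | COc1cc(OC)c(I)c(C)c1OC | intermediate
6 | orsellinic acid (2,4-dihydroxy-6-methylbenzoic acid) | Cc1cc(O)cc(O)c1C(=O)O | starting material
7 | benzyl bromide | BrCc1ccccc1 | starting material
8 | benzyl orsellinate (benzyl 2,4-dihydroxy-6-methylbenzoate) | Cc1cc(O)cc(O)c1C(=O)OCc1ccccc1 | intermediate
9 | carbon monoxide | [C-]#[O+] | starting material
10 | benzyl 2-hydroxy-6-methyl-4-[(2,4,5-trimethoxy-6-methylbenzoyl)oxy]benzoate | COc1cc(OC)c(C(=O)Oc2cc(C)c(C(=O)OCc3ccccc3)c(O)c2)c(C)c1OC | intermediate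
11 | 2-hydroxy-6-methyl-4-[(2,4,5-trimethoxy-6-methylbenzoyl)oxy]benzoic acid | COc1cc(OC)c(C(=O)Oc2cc(C)c(C(=O)O)c(O)c2)c(C)c1OC | intermediate
12 | 2-hydroxy-6-methyl-4-[(2,4,5-trimethoxy-6-methylbenzoyl)oxy]benzoic trifluoroacetic anhydride | COc1cc(OC)c(C(=O)Oc2cc(C)c(C(=O)OC(=O)C(F)(F)F)c(O)c2)c(C)c1OC | intermediate (not isolated)
13 | benzyl 2-hydroxy-4-({2-hydroxy-6-methyl-4-[(2,4,5-trimethoxy-6-methylbenzoyl)oxy]benzoyl}oxy)-6-methylbenzoate | COc1cc(OC)c(C(=O)Oc2cc(C)c(C(=O)Oc3cc(C)c(C(=O)OCc4ccccc4)c(O)c3)c(O)c2)c(C)c1OC | intermediate
14 | 2-hydroxy-4-({2-hydroxy-6-methyl-4-[(2,4,5-trimethoxy-6-methylbenzoyl)oxy]benzoyl}oxy)-6-methylbenzoic acid | COc1cc(OC)c(C(=O)Oc2cc(C)c(C(=O)Oc3cc(C)c(C(=O)O)c(O)c3)c(O)c2)c(C)c1OC | target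

## Step count and risks

Total step count: 8. Longest linear sequence: 7 steps (steps 1, 2, 3, 5, 6, 7 and 8, from 1 to 14). Step 4 is the only step off this line.

**Step 5 (key step).** The most likely failure is slow oxidative addition and slow turnover with the electron-rich, di-ortho-substituted iodide. Reductive loss of iodine from the arylpalladium species, or direct aryl–oxygen coupling without CO uptake, could then compete. Partial acylation of the chelated C2 hydroxyl is a lesser concern. The fallback gives up the carbonylation and makes the hindered acid in the classical way, starting from 5. Iodine–lithium exchange (n-BuLi, THF, −78 °C) would give (2,4,5-trimethoxy-6-methylphenyl)lithium F1. Quenching with CO2 and acidifying with aqueous HCl would give 2,4,5-trimethoxy-6-methylbenzoic acid F2. Treating F2 and 8 with trifluoroacetic anhydride in toluene would form 2,4,5-trimethoxy-6-methylbenzoic trifluoroacetic anhydride F3 in the flask, whose acylium-like aroyl group should acylate the C4 phenol of 8. The route is rejoined at 10.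

**Step 7.** Two processes threaten this step. The unprotected ring B C2 hydroxyl of 11 may be acylated by the mixed anhydride, leading to oligomers. Alternatively, the weakly donating 4-aroyloxy group may support the acylium too little, so that the phenol attacks the trifluoroacetyl carbon. The fallback masks that hydroxyl and uses a carbodiimide, starting from 10. Chloromethyl methyl ether and i-Pr2NEt in CH2Cl2 would give benzyl 2-(methoxymethoxy)-6-methyl-4-[(2,4,5-trimethoxy-6-methylbenzoyl)oxy]benzoate F4. Hydrogenolysis (H2, 10 % Pd/C, EtOAc) would give 2-(methoxymethoxy)-6-methyl-4-[(2,4,5-trimethoxy-6-methylbenzoyl)oxy]benzoic acid F5. Steglich esterification of F5 with 8 (DCC, DMAP cat., CH2Cl2) would give benzyl 2-hydroxy-4-({2-(methoxymethoxy)-6-methyl-4-[(2,4,5-trimethoxy-6-methylbenzoyl)oxy]benzoyl}oxy)-6-methylbenzoate F6. Removal of the acetal with wet trifluoroacetic acid in CH2Cl2 at 0 °C, which leaves aryl and benzyl esters alone, would rejoin the route at 13.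

**Step 3.** The risk is incomplete regiocontrol, with some iodination between the two methoxy groups or some di-iodination giving a mixture that is hard to separate. The fallback turns the mixture into one compound and then uses metal–halogen exchange, which prefers the other site. Starting from 4, excess NIS with TFA in MeCN at 50 °C would give 1,3-diiodo-2,4,5-trimethoxy-6-methylbenzene F7. Treatment with i-PrMgCl·LiCl in THF at −40 °C should exchange only the iodine flanked by two coordinating methoxy groups, giving (3-iodo-2,5,6-trimethoxy-4-methylphenyl)magnesium chloride F8. Protonation with aqueous HCl would rejoin the route at 5.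

## Further compounds

F1 | step 5 | (2,4,5-trimethoxy-6-methylphenyl)lithium | [Li]c1c(C)c(OC)c(OC)cc1OC
F2 | step 5 | 2,4,5-trimethoxy-6-methylbenzoic acid | COc1cc(OC)c(C(=O)O)c(C)c1OC
F3 | step 5 | 2,4,5-trimethoxy-6-methylbenzoic trifluoroacetic anhydride | COc1cc(OC)c(C(=O)OC(=O)C(F)(F)F)c(C)c1OC
F4 | step 7 | benzyl 2-(methoxymethoxy)-6-methyl-4-[(2,4,5-trimethoxy-6-methylbenzoyl)oxy]benzoate | COCOc1cc(OC(=O)c2c(C)c(OC)c(OC)cc2OC)cc(C)c1C(=O)OCc1ccccc1
F5 | step 7 | 2-(methoxymethoxy)-6-methyl-4-[(2,4,5-trimethoxy-6-methylbenzoyl)oxy]benzoic acid | COCOc1cc(OC(=O)c2c(C)c(OC)c(OC)cc2OC)cc(C)c1C(=O)O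
F6 | step 7 | benzyl 2-hydroxy-4-({2-(methoxymethoxy)-6-methyl-4-[(2,4,5-trimethoxy-6-methylbenzoyl)oxy]benzoyl}oxy)-6-methylbenzoate | COCOc1cc(OC(=O)c2c(C)c(OC)c(OC)cc2OC)cc(C)c1C(=O)Oc1cc(C)c(C(=O)OCc2ccccc2)c(O)c1
F7 | step 3 | 1,3-diiodo-2,4,5-trimethoxy-6-methylbenzene | COc1c(I)c(OC)c(I)c(C)c1OC
F8 | step 3 | (3-iodo-2,5,6-trimethoxy-4-methylphenyl)magnesium chloride | COc1c([Mg]Cl)c(OC)c(I)c(C)c1OC
A1 | alternative 1 | ethyl 5-methoxy-6-methyl-2,4-dioxocyclohexane-1-carboxylate (mixture of diastereomers and enol forms) | CCOC(=O)C1C(C)C(OC)C(=O)CC1=O
A2 | alternative 1 | methyl (Z)-2-methoxybut-2-enoate | C/C=C(\OC)C(=O)OC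
A3 | alternative 1 | ethyl acetoacetate | CCOC(=O)CC(C)=O
A4 | alternative 1 | ethyl 2,4-dihydroxy-5-methoxy-6-methylbenzoate | CCOC(=O)c1c(C)c(OC)c(O)cc1O
A5 | alternative 1 | 2,4,5-trimethoxy-6-methylbenzoic acid (also reached in alternative 3) | COc1cc(OC)c(C(=O)O)c(C)c1OC
A6 | alternative 2 | benzyl 2-hydroxy-6-methyl-4-(triisopropylsilyloxy)benzoate | Cc1cc(O[Si](C(C)C)(C(C)C)C(C)C)cc(O)c1C(=O)OCc1ccccc1
A7 | alternative 2 | benzyl (E)-5-diazo-3-methyl-4-oxopent-2-enoate | O=C(OCc1ccccc1)/C=C(\C)C(=O)C=[N+]=[N-]
A8 | alternative 2 | (triisopropylsilyloxy)ethyne | C#CO[Si](C(C)C)(C(C)C)C(C)C
A9 | alternative 3 | methyl 2-hydroxy-4-methoxy-6-methylbenzoate | COC(=O)c1c(C)cc(OC)cc1O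
A10 | alternative 3 | methyl 3,3,4-trimethoxy-2-methyl-6-oxocyclohexa-1,4-diene-1-carboxylate | COC(=O)C1=C(C)C(OC)(OC)C(OC)=CC1=O
A11 | alternative 3 | methyl 2-hydroxy-4,5-dimethoxy-6-methylbenzoate | COC(=O)c1c(C)c(OC)c(OC)cc1O
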